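## The problem

Compound 22 is a 2-arylbenzofuran in which a resorcinol ring (ring B, C1' to C6') is bonded through C1' to C2 of a benzofuran whose benzo ring (ring A) carries a hydroxyl at C6 and a prenyl (3-methylbut-2-en-1-yl) group at C7. There is no stereocentre and no ring that is hard to close, so the task is purely regiochemical: three prenyl groups must go onto three particular carbons of two electron-rich rings. Ring B is the hard part, because its prenyl groups stand at C2' and C6', the carbons flanking the aryl–furan bond, while C4', between the two hydroxyls, stays free although any electrophilic prenylation of a 5-arylresorcinol would attack it first. Two substituents ortho to the C2–C1' bond also crowd that bond, which argues for forming it before they are in place. Every prenyl group lies next to a free phenol, so the finished skeleton will not stand strong acid (chroman closure, addition to the alkenes), unpoisoned hydrogenation or oxidants. The enabling feature is that C2' is ortho to O3', C6' is ortho to O5', and the only other ortho carbon of either oxygen is the shared C4'. If C4' carries a removable substituent, an allyl group passed from O3' and O5' to carbon can only arrive at C2' and C6'; a carboxyl group qualifies, because 2,6-dihydroxybenzoic acids lose CO2 easily and the matching phloroglucinol carboxylate is commercial.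

## Retrosynthesis

**22 to 20 to 19 (unmasking).** The C4'–H bond of 22 is traced back to a C4'–CO2Me bond in the triphenol ester 20, to be cleaved by saponification and decarboxylation. A carboxyl blocker is preferred to a halogen or silyl blocker because it leaves under aqueous base, which the prenyl groups tolerate. Ester 20 comes from 19 by loss of the methoxymethyl acetal on O6, the one protecting group in the plan. The acetal is removed before the ester so that, during the only acidic step, both ring B phenols are still hydrogen-bonded to the ester and therefore less nucleophilic.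

**19 to 17 (key disconnection).** The two ring B aryl–CH2 bonds of 19 (C2'–CH2 and C6'–CH2, at C3 and C5 of the benzoate) are cut and reconnected as O–CMe2 bonds of the bis(1,1-dimethylallyl) ether 17. Direct C-prenylation would go to C4', to C3 of the furan and to ring A. A cross-coupling at C2'/C6' would first need a selective dihalogenation of the same positions and would have to form two bonds beside the biaryl axis. The sigmatropic route takes its regiochemistry from the oxygens already present and delivers the linear prenyl group by allylic inversion. Ether 17 has no carbon substituent on ring B beyond the blocker. The forward step must make both shifts go to the open ortho carbons without ionizing the tertiary ethers.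

**17 to 15 to 14 to 13 plus 3 (tertiary ethers).** Tertiary allyl aryl ethers cannot be made by direct displacement. The O–CMe2 bonds are therefore formed by copper-catalysed propargylic substitution with the propargylic carbonate 3, and the alkynes are then semihydrogenated (15 to 17). The two ethers are put on one after the other, 13 to mono ether 14 and 14 to bis ether 15. The first etherification of a 2,6-dihydroxyaryl carbonyl compound is the easy one. The second must alkylate a hydroxyl that is chelated to the ester and flanked by it, and is given its own charge of reagent and catalyst.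

**13 to 10 plus 12 (biaryl bond).** The C2–C1' bond is cut by a Suzuki–Miyaura disconnection into benzofuran-2-boronate 10 and aryl triflate 12. Boron goes on the benzofuran because C2–H is its most acidic position. The triflate goes on ring B because C1' corresponds to the 4-oxygen of a phloroglucinol carboxylate. The coupling joins two halves of similar size, at a stage when both positions ortho to the new bond on ring B are still hydrogen.

**12 to 11.** Triflate 12 comes from methyl 2,4,6-trihydroxybenzoate (11) by sulfonylation of the 4-hydroxyl, the only one not hydrogen-bonded to the ester and the most acidic.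

**10 to 8 to 7 to 6 to 5 to 4 plus 3 (ring A half).** The C2–B bond of 10 comes from lithiation of acetal 8, made from phenol 7. The C7–CH2 bond of 7 is cut in the same way as on ring B: back to 1,1-dimethylallyl ether 6, its alkyne 5, and benzofuran-6-ol (4) plus carbonate 3. The forward Claisen shift must choose C7 over C5, for which the bond fixation of the benzofuran is relied upon.

**3 to 1.** Carbonate 3 is the methoxycarbonyl derivative of 2-methylbut-3-yn-2-ol (1). A storable, distillable electrophile is preferred to activation in the flask because one batch serves all three etherifications.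

## Roads not taken

**Alternative 1:** Ring A is cut at C3a–C4 and grown onto a furan. Racemic keto acetal A2 (a 5-aryl-2-furyl unit carrying the chain CH(prenyl)–CO–CH2–CH(OEt)2) is treated with acid; furan C3 attacks the oxocarbenium ion, and loss of ethanol and enolization give phenol A1, the target with both ring B oxygens silylated.
- Merits: the C6 hydroxyl and C7 prenyl are placed by the constitution of the chain, so there is no C5/C7 question and O6 needs no protecting group. Here this road is better than the chosen plan, which relies on a regiochemical preference in step 4.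
- Weak points: the ring closure is a dehydrative aromatization in acid on a substrate with three prenyl groups, two silyl ethers and a 2,5-disubstituted furan. Furan C3 is its less nucleophilic position. Above all, ring B with its C2'/C6' prenyl pair must already be present in A2, so the central problem is moved into the starting material, not solved.
- Comparison: the chosen plan buys ring A ready-made, uses acid only for an acetal hydrolysis at room temperature, and solves ring B.

**Alternative 2:** The furan is cut at C2=C3. Phosphonium salt A4, an ortho-acyloxybenzyl salt whose ester is derived from ring B acid A5, is deprotonated; the ylide attacks the ester carbonyl and loss of triphenylphosphine oxide gives the tris(methoxymethyl) ether A3.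
- Merits: the halves are joined by an ester bond, and ring A substitution is fixed in the salicyl half. The prenyl groups of A5 could be set by directed metalation between the carboxyl-derived group and each acetal oxygen. That regiocontrol is as clean as the chosen plan's and needs no blocking group.
- Weak points: the carbonyl the ylide must attack sits between two ortho prenyl groups, and the phenol that must be acylated is also flanked on both sides, so both esterification and Wittig closure are hindered. Three acetals must be removed by acid at the very end, with all three prenylphenol units exposed at once. The salicyl half needs its own multistep synthesis.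
- Comparison: the chosen plan forms the aryl–furan bond by cross-coupling while both ortho positions of ring B are hydrogen, carries one acetal instead of three, and is shorter.

**Alternative 3:** Ring B is cut at C3'–C4', C5'–C6' and C2'–C3'. Racemic cyclobutenone A7 opens thermally to a vinylketene, which adds silyl ynol ether A8; ring opening and six-electron electrocyclization give the mono-silylated resorcinol A6.
- Merits: every ring B substituent is placed by the mechanism, so the innate reactivity of C4' never has to be overridden and no blocker is carried. One step makes a pentasubstituted benzene. In this respect it is superior.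
- Weak points: A7, a 2,3,4-trisubstituted cyclobutenone with a heteroaryl and two prenyl groups, would cost more steps than all of ring B costs in the chosen plan. The vinylketene has allylic C–H bonds and trisubstituted alkenes within reach, so hydrogen shifts and intramolecular ene or cycloaddition pathways compete. A8 is sensitive and must be prepared. The differentiation of O3' and O5' is wasted on a target with two free hydroxyls.
- Comparison: the chosen plan uses commodity starting materials and exploits the symmetry of ring B, setting both prenyl groups in one operation.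

Key step: step 12

Remark on the chemistry: the target has no stereocentre. Prenyl means 3-methylbut-2-en-1-yl. Ring B positions C1', C2', C3', C4', C5', C6' of the target are C4, C3, C2, C1, C6, C5 of the benzoate intermediates.

## Route

Step 1
Reactants: 1 2-methylbut-3-yn-2-ol
Product: 3 methyl 2-methylbut-3-yn-2-yl carbonate, via lithium 2-methylbut-3-yn-2-olate 2 (not isolated)
Conditions: n-BuLi (1.0 equiv), THF, −78 °C; then ClCO2Me, −78 °C to rt
Reagents that add atoms: methyl chloroformate, COC(Cl)=O
Why: O-acylation of a tertiary lithium alkoxide with a chloroformate; one equivalent of base removes the hydroxyl proton before the alkyne proton. The carbonate is a stable liquid that can be distilled and stored for the three etherifications.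

Step 2
Reactants: 4 benzofuran-6-ol; 3 methyl 2-methylbut-3-yn-2-yl carbonate
Product: 5 6-[(2-methylbut-3-yn-2-yl)oxy]-1-benzofuran
Conditions: DBU, CuCl2·2H2O (cat.), MeCN, 0 °C to rt
Reagents that add atoms: none
Why: Copper-catalysed propargylic substitution: the copper acetylide of 3 loses methyl carbonate (as CO2 and methoxide) to give an allenylidene-type electrophile that the phenoxide captures at the tertiary carbon. This is the standard way to aryl 1,1-dimethylpropargyl ethers, which direct displacement cannot give.

Step 3
Reactants: 5 6-[(2-methylbut-3-yn-2-yl)oxy]-1-benzofuran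
Product: 6 6-[(2-methylbut-3-en-2-yl)oxy]-1-benzofuran
Conditions: H2 (1 atm), Pd/CaCO3 poisoned with Pb(OAc)2 (Lindlar catalyst), quinoline, EtOAc, rt
Reagents that add atoms: none
Why: Lindlar semihydrogenation stops the terminal alkyne at the vinyl group; the poisoned catalyst leaves the furan C2=C3 bond alone, and room temperature avoids propargyl rearrangement to a chromene.

Step 4
Reactants: 6 6-[(2-methylbut-3-en-2-yl)oxy]-1-benzofuran
Product: 7 7-prenyl-1-benzofuran-6-ol
Conditions: PhNEt2, 130 °C, Ar
Reagents that add atoms: none
Why: Aromatic Claisen rearrangement: a chair [3,3] shift bonds the vinyl CH2 to C7, so the tertiary ether becomes a linear prenyl group, and enolization restores the phenol. C7 should be favoured over C5 because C6–C7 has the higher double-bond character in a benzofuran, as in 2-naphthyl and coumarin-7-yl allyl ethers.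

Step 5
Reactants: 7 7-prenyl-1-benzofuran-6-ol
Product: 8 6-(methoxymethoxy)-7-prenyl-1-benzofuran
Conditions: MOMCl, iPr2NEt, CH2Cl2, 0 °C to rt
Reagents that add atoms: chloromethyl methyl ether (MOMCl), COCCl
Why: O-alkylation of the phenol with an α-chloro ether under amine base. The acetal tolerates the organolithium, the basic coupling, the copper/DBU etherifications and the heating that follow.

Step 6
Reactants: 8 6-(methoxymethoxy)-7-prenyl-1-benzofuran
Product: 10 2-[6-(methoxymethoxy)-7-prenyl-1-benzofuran-2-yl]-4,4,5,5-tetramethyl-1,3,2-dioxaborolane, via C2-lithiated benzofuran 9 (not isolated)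
Conditions: n-BuLi, THF, −78 °C; then iPrOBpin, −78 °C to rt; aq NH4Cl
Reagents that add atoms: 2-isopropoxy-4,4,5,5-tetramethyl-1,3,2-dioxaborolane (iPrOBpin), CC(C)OB1OC(C)(C)C(C)(C)O1
Why: C2–H is the most acidic hydrogen of a benzofuran and is removed quickly at −78 °C, well before the benzylic/allylic CH2 or the position ortho to the acetal. Trapping with the borate gives the pinacol boronate (lithiation–borylation).

Step 7
Reactants: 11 methyl 2,4,6-trihydroxybenzoate
Product: 12 methyl 2,6-dihydroxy-4-{[(trifluoromethyl)sulfonyl]oxy}benzoate
Conditions: PhNTf2 (1 equiv), Et3N (1 equiv), THF, 0 °C to rt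
Reagents that add atoms: N-phenylbis(trifluoromethanesulfonimide) (PhNTf2), O=S(=O)(N(c1ccccc1)S(=O)(=O)C(F)(F)F)C(F)(F)F
Why: Selective O-sulfonylation: the 4-hydroxyl is the most acidic and the only one not hydrogen-bonded to the ester, so one equivalent of base and a mild triflyl donor should react there. The 7-selective triflation of 5,7-dihydroxy aryl ketones is the analogy.

Step 8
Reactants: 10 2-[6-(methoxymethoxy)-7-prenyl-1-benzofuran-2-yl]-4,4,5,5-tetramethyl-1,3,2-dioxaborolane; 12 methyl 2,6-dihydroxy-4-{[(trifluoromethyl)sulfonyl]oxy}benzoate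
Product: 13 methyl 2,6-dihydroxy-4-[6-(methoxymethoxy)-7-prenyl-1-benzofuran-2-yl]benzoate
Conditions: Pd(dppf)Cl2 (cat.), K3PO4, 1,4-dioxane/H2O, 70 °C
Reagents that add atoms: none
Why: Suzuki–Miyaura coupling: zerovalent palladium inserts into the C–OTf bond para to the ester, the boronate transfers the benzofuran-2-yl group, and reductive elimination forms C2–C1'. Both carbons ortho to the triflate are unsubstituted, and hydrogen-bonded phenols are tolerated in couplings of hydroxyaryl triflates.

Step 9
Reactants: 13 methyl 2,6-dihydroxy-4-[6-(methoxymethoxy)-7-prenyl-1-benzofuran-2-yl]benzoate; 3 methyl 2-methylbut-3-yn-2-yl carbonate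
Product: 14 methyl 2-hydroxy-4-[6-(methoxymethoxy)-7-prenyl-1-benzofuran-2-yl]-6-[(2-methylbut-3-yn-2-yl)oxy]benzoate
Conditions: 3 (1.2 equiv), DBU, CuCl2·2H2O (cat.), MeCN, 0 °C
Reagents that add atoms: none
Why: Copper-catalysed propargylic etherification as in step 2; DBU turns a chelated hydroxyl into a phenoxide, and mono-etherification of 2,6-dihydroxyaryl carbonyl compounds with 1,1-dimethylpropargyl electrophiles is well known. Any bis ether 15 formed alongside is carried forward with 14.

Step 10
Reactants: 14 methyl 2-hydroxy-4-[6-(methoxymethoxy)-7-prenyl-1-benzofuran-2-yl]-6-[(2-methylbut-3-yn-2-yl)oxy]benzoate; 3 methyl 2-methylbut-3-yn-2-yl carbonate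
Product: 15 methyl 4-[6-(methoxymethoxy)-7-prenyl-1-benzofuran-2-yl]-2,6-bis[(2-methylbut-3-yn-2-yl)oxy]benzoate
Conditions: 3 (excess, in portions), DBU, CuCl2·2H2O (cat.), MeCN, 0 °C to rt
Reagents that add atoms: none
Why: Second copper-catalysed propargylic etherification, on the remaining ester-chelated hydroxyl. The cationic copper allenylidene is a small, reactive electrophile suited to flanked, electron-poor phenoxides, and fresh reagent and catalyst drive the slower second alkylation without long exposure of the first ether.

Step 11
Reactants: 15 methyl 4-[6-(methoxymethoxy)-7-prenyl-1-benzofuran-2-yl]-2,6-bis[(2-methylbut-3-yn-2-yl)oxy]benzoate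
Product: 17 methyl 4-[6-(methoxymethoxy)-7-prenyl-1-benzofuran-2-yl]-2,6-bis[(2-methylbut-3-en-2-yl)oxy]benzoate, via half-reduced alkenyl alkynyl diether 16 (not isolated)
Conditions: H2 (1 atm), Pd/CaCO3 poisoned with Pb(OAc)2 (Lindlar catalyst), quinoline, EtOAc, rt
Reagents that add atoms: none
Why: Lindlar semihydrogenation of both terminal alkynes. The trisubstituted prenyl alkene and the benzofuran are not reduced on the poisoned catalyst, and hydrogen uptake is followed so the vinyl groups are not reduced further.

Step 12
Reactants: 17 methyl 4-[6-(methoxymethoxy)-7-prenyl-1-benzofuran-2-yl]-2,6-bis[(2-methylbut-3-en-2-yl)oxy]benzoate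
Product: 19 methyl 2,6-dihydroxy-4-[6-(methoxymethoxy)-7-prenyl-1-benzofuran-2-yl]-3,5-diprenylbenzoate, via mono-rearranged phenol 18 (not isolated)
Conditions: PhNEt2, 135 °C, Ar
Reagents that add atoms: none
Why: Each aryl 1,1-dimethylallyl ether undergoes a concerted suprafacial [3,3] shift through a chair transition state: the vinyl CH2 bonds to the free ortho carbon (benzoate C3, then C5; C2' and C6' of the target) as the O–CMe2 bond breaks, so the allyl unit is inverted and arrives as a linear prenyl group. The 6-prenylcyclohexa-2,4-dienone formed enolizes at once to a phenol held by a hydrogen bond to the ester. The closest known reaction type is the aromatic Claisen rearrangement of aryl 1,1-dimethylallyl ethers to ortho-prenylphenols, run here twice on one ring by way of 18. No ring closes and no stereocentre is formed. The selectivity needed is C3/C5 against C1: C1 carries the ester, so a shift there would give a crowded quaternary dienone that cannot enolize, whereas the shift to the CH carbon is made irreversible by tautomerization. Ring A offers no competing site because O6 is an acetal, not an allyl ether. The weakly basic amine solvent scavenges traces of acid that would ionize the tertiary ethers or close the new ortho-prenylphenols to chromans. Tertiary ethers of this kind rearrange well below the temperature simple allyl ethers need, which keeps the acetal and the C7 prenyl group safe.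

Step 13
Reactants: 19 methyl 2,6-dihydroxy-4-[6-(methoxymethoxy)-7-prenyl-1-benzofuran-2-yl]-3,5-diprenylbenzoate
Product: 20 methyl 2,6-dihydroxy-4-(6-hydroxy-7-prenyl-1-benzofuran-2-yl)-3,5-diprenylbenzoate
Conditions: HCl (0.5 M in MeOH), THF, 0 °C to rt
Reagents that add atoms: none
Why: Acid-catalysed acetal exchange with methanol frees the phenol. Aryl methoxymethyl ethers cleave in dilute methanolic HCl at room temperature, conditions under which trisubstituted alkenes are protonated only slowly, and the ring B phenols are still tied to the ester.

Step 14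
Reactants: 20 methyl 2,6-dihydroxy-4-(6-hydroxy-7-prenyl-1-benzofuran-2-yl)-3,5-diprenylbenzoate
Product: 22 5-(6-hydroxy-7-prenyl-1-benzofuran-2-yl)-4,6-diprenylbenzene-1,3-diol, via free carboxylic acid 21 (not isolated)
Conditions: NaOH (2 M aq), MeOH, reflux, Ar; then NaH2PO4 to pH 5–6, 50 °C
Reagents that add atoms: none
Why: Saponification followed by decarboxylation of the 2,6-dihydroxybenzoic acid: ipso protonation of the electron-rich ring through its keto tautomer, then loss of CO2. This is the established way to remove an ester blocking group from resorcylate esters, and it needs no acid stronger than a phosphate buffer.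

## Compound list

1 | 2-methylbut-3-yn-2-ol | CC(C)(O)C#C | starting material
2 | lithium 2-methylbut-3-yn-2-olate | [Li]OC(C)(C)C#C | intermediate
3 | methyl 2-methylbut-3-yn-2-yl carbonate | COC(=O)OC(C)(C)C#C | intermediate
4 | benzofuran-6-ol | Oc1ccc2ccoc2c1 | starting material
5 | 6-[(2-methylbut-3-yn-2-yl)oxy]-1-benzofuran | C#CC(C)(C)Oc1ccc2ccoc2c1 | intermediate
6 | 6-[(2-methylbut-3-en-2-yl)oxy]-1-benzofuran | C=CC(C)(C)Oc1ccc2ccoc2c1 | intermediate
7 | 7-(3-methylbut-2-en-1-yl)-1-benzofuran-6-ol | CC(C)=CCc1c(O)ccc2ccoc12 | intermediate
8 | 6-(methoxymethoxy)-7-(3-methylbut-2-en-1-yl)-1-benzofuran | COCOc1ccc2ccoc2c1CC=C(C)C | intermediate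
9 | [6-(methoxymethoxy)-7-(3-methylbut-2-en-1-yl)-1-benzofuran-2-yl]lithium | [Li]c1cc2ccc(OCOC)c(CC=C(C)C)c2o1 | intermediate
10 | 2-[6-(methoxymethoxy)-7-(3-methylbut-2-en-1-yl)-1-benzofuran-2-yl]-4,4,5,5-tetramethyl-1,3,2-dioxaborolane | CC1(C)OB(OC1(C)C)c1cc2ccc(OCOC)c(CC=C(C)C)c2o1 | intermediate
11 | methyl 2,4,6-trihydroxybenzoate | COC(=O)c1c(O)cc(O)cc1O | starting material
12 | methyl 2,6-dihydroxy-4-{[(trifluoromethyl)sulfonyl]oxy}benzoate | COC(=O)c1c(O)cc(OS(=O)(=O)C(F)(F)F)cc1O | intermediate
13 | methyl 2,6-dihydroxy-4-[6-(methoxymethoxy)-7-(3-methylbut-2-en-1-yl)-1-benzofuran-2-yl]benzoate | COC(=O)c1c(O)cc(-c2cc3ccc(OCOC)c(CC=C(C)C)c3o2)cc1O | intermediate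
14 | methyl 2-hydroxy-4-[6-(methoxymethoxy)-7-(3-methylbut-2-en-1-yl)-1-benzofuran-2-yl]-6-[(2-methylbut-3-yn-2-yl)oxy]benzoate | COC(=O)c1c(O)cc(-c2cc3ccc(OCOC)c(CC=C(C)C)c3o2)cc1OC(C)(C)C#C | intermediate
15 | methyl 4-[6-(methoxymethoxy)-7-(3-methylbut-2-en-1-yl)-1-benzofuran-2-yl]-2,6-bis[(2-methylbut-3-yn-2-yl)oxy]benzoate | COC(=O)c1c(OC(C)(C)C#C)cc(-c2cc3ccc(OCOC)c(CC=C(C)C)c3o2)cc1OC(C)(C)C#C | intermediate
16 | methyl 4-[6-(methoxymethoxy)-7-(3-methylbut-2-en-1-yl)-1-benzofuran-2-yl]-2-[(2-methylbut-3-en-2-yl)oxy]-6-[(2-methylbut-3-yn-2-yl)oxy]benzoate | COC(=O)c1c(OC(C)(C)C=C)cc(-c2cc3ccc(OCOC)c(CC=C(C)C)c3o2)cc1OC(C)(C)C#C | intermediate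
17 | methyl 4-[6-(methoxymethoxy)-7-(3-methylbut-2-en-1-yl)-1-benzofuran-2-yl]-2,6-bis[(2-methylbut-3-en-2-yl)oxy]benzoate | COC(=O)c1c(OC(C)(C)C=C)cc(-c2cc3ccc(OCOC)c(CC=C(C)C)c3o2)cc1OC(C)(C)C=C | intermediate
18 | methyl 2-hydroxy-4-[6-(methoxymethoxy)-7-(3-methylbut-2-en-1-yl)-1-benzofuran-2-yl]-3-(3-methylbut-2-en-1-yl)-6-[(2-methylbut-3-en-2-yl)oxy]benzoate | COC(=O)c1c(O)c(CC=C(C)C)c(-c2cc3ccc(OCOC)c(CC=C(C)C)c3o2)cc1OC(C)(C)C=C | intermediate
19 | methyl 2,6-dihydroxy-4-[6-(methoxymethoxy)-7-(3-methylbut-2-en-1-yl)-1-benzofuran-2-yl]-3,5-bis(3-methylbut-2-en-1-yl)benzoate | COC(=O)c1c(O)c(CC=C(C)C)c(-c2cc3ccc(OCOC)c(CC=C(C)C)c3o2)c(CC=C(C)C)c1O | intermediate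
20 | methyl 2,6-dihydroxy-4-[6-hydroxy-7-(3-methylbut-2-en-1-yl)-1-benzofuran-2-yl]-3,5-bis(3-methylbut-2-en-1-yl)benzoate | COC(=O)c1c(O)c(CC=C(C)C)c(-c2cc3ccc(O)c(CC=C(C)C)c3o2)c(CC=C(C)C)c1O | intermediate
21 | 2,6-dihydroxy-4-[6-hydroxy-7-(3-methylbut-2-en-1-yl)-1-benzofuran-2-yl]-3,5-bis(3-methylbut-2-en-1-yl)benzoic acid | OC(=O)c1c(O)c(CC=C(C)C)c(-c2cc3ccc(O)c(CC=C(C)C)c3o2)c(CC=C(C)C)c1O | intermediate
22 | 5-[6-hydroxy-7-(3-methylbut-2-en-1-yl)-1-benzofuran-2-yl]-4,6-bis(3-methylbut-2-en-1-yl)benzene-1,3-diol | CC(C)=CCc1c(O)cc(O)c(CC=C(C)C)c1-c1cc2ccc(O)c(CC=C(C)C)c2o1 | target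

## Step count and least certain steps

Total: 14 steps. Longest linear sequence: 13 steps (steps 1 to 6 and 8 to 14, from 1); step 7 makes the ring B partner.

**Step 12 (key step).** The most likely failure is heterolysis of the tertiary allylic C–O bonds instead of the concerted shift. The departing aryloxide is stabilised by the ortho ester, so isoprene may be lost or the allyl unit may recombine unselectively. The second shift must also place a prenyl group beside the benzofuran and may stall at 18. A detour through the ester-bearing carbon followed by a Cope shift would deliver a 1,1-dimethylallyl group, and long heating could close chromans. Fallback: set out from 13 and O-alkylate both hydroxyls with prenyl bromide and K2CO3 in DMF to give methyl 4-[6-(methoxymethoxy)-7-prenyl-1-benzofuran-2-yl]-2,6-bis(prenyloxy)benzoate F1. Then move the prenyl groups from oxygen to carbon by the 1,3-shift of aryl prenyl ethers promoted by activated magnesium silicate (MgSiO3, Florisil) in warm toluene. This is an ion-pair pathway, not a pericyclic one, and here the ortho and para carbons of each ether oxygen are both wanted positions. The fallback returns to the route at 19.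

**Step 10.** The second etherification may stall, because the remaining hydroxyl of 14 is hydrogen-bonded to the ester and flanked by it, so the copper electrophile may be consumed by methoxide or DBU instead. Fallback: set out from 13 and form the tertiary allyl ethers directly by palladium-catalysed decarboxylative allylic etherification with tert-butyl 2-methylbut-3-en-2-yl carbonate F2 (from 2-methylbut-3-en-2-ol and Boc2O) and Pd(PPh3)4 in THF at 0 °C. The phenoxide attacks the π-allyl complex of divalent palladium at its more substituted end, first giving methyl 2-hydroxy-4-[6-(methoxymethoxy)-7-prenyl-1-benzofuran-2-yl]-6-[(2-methylbut-3-en-2-yl)oxy]benzoate F3 and then, with more F2, the bis ether. The fallback returns at 17 and bypasses steps 9 to 11.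

**Step 4.** The shift may divide between C7 and C5, and some ether may lose isoprene. Fallback: set out from 4 and replace the sigmatropic step by directed metalation. The phenol is protected as 6-(methoxymethoxy)-1-benzofuran F4 (MOMCl, iPr2NEt), and C2 is blocked by lithiation and silylation to [6-(methoxymethoxy)-1-benzofuran-2-yl]trimethylsilane F5 (n-BuLi, Me3SiCl). C7, between the acetal oxygen and O1, is then lithiated (s-BuLi, TMEDA, −78 °C), transmetalated with CuBr·SMe2 and alkylated with prenyl bromide to [6-(methoxymethoxy)-7-prenyl-1-benzofuran-2-yl]trimethylsilane F6. Bu4NF removes the silyl group, and the fallback returns at 8.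

**Step 7.** Sulfonylation may lose site selectivity or go twice, since the ortho hydroxyls are only partly deactivated. Fallback: set out from 10 and couple it with a different ring B partner, built from commercial 2,4,6-trihydroxybenzoic acid F7. The acid and one ortho hydroxyl are tied into 5,7-dihydroxy-2,2-dimethyl-4H-1,3-benzodioxin-4-one F8 (acetone, (CF3CO)2O, CF3CO2H). The remaining chelated 5-hydroxyl is clearly less reactive than the 7-hydroxyl, so Tf2O/pyridine should give 5-hydroxy-2,2-dimethyl-4-oxo-4H-1,3-benzodioxin-7-yl trifluoromethanesulfonate F9. Suzuki–Miyaura coupling with 10 (Pd(dppf)Cl2, K3PO4) gives 5-hydroxy-7-[6-(methoxymethoxy)-7-prenyl-1-benzofuran-2-yl]-2,2-dimethyl-4H-1,3-benzodioxin-4-one F10, and NaOMe in MeOH opens the dioxinone to the methyl ester, returning at 13.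

**Step 13.** Acid may damage the prenyl groups before or after the acetal is gone, by cyclization onto the neighbouring phenols or by addition of methanol or HCl. Fallback: set out from 19 and avoid protic acid. Me3SiOTf with 2,2'-bipyridyl in MeCN at 0 °C exchanges the aryl acetal for a silyl ether under amine-buffered aprotic conditions, giving methyl 2,6-dihydroxy-3,5-diprenyl-4-[7-prenyl-6-(trimethylsilyloxy)-1-benzofuran-2-yl]benzoate F11. Any silylation of the ring B hydroxyls is undone in the same work-up, and water at neutral pH cleaves the silyl ether, returning at 20.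

**Step 14.** Hydroxide may fail to attack the ester carbonyl, which is flanked by two phenoxides and enriched by them, and long heating of the triphenoxide invites oxidation. Fallback: set out from 20 and break the O–CH3 bond instead of the acyl–oxygen bond by SN2 demethylation with NaSEt in DMF at 100 °C. This gives the carboxylate of 21, which after adjustment to pH 5–6 loses CO2 on gentle warming, returning at 22. No new compound is made.

## Further compounds

F1 | step 12 | methyl 4-[6-(methoxymethoxy)-7-(3-methylbut-2-en-1-yl)-1-benzofuran-2-yl]-2,6-bis[(3-methylbut-2-en-1-yl)oxy]benzoate | COC(=O)c1c(OCC=C(C)C)cc(-c2cc3ccc(OCOC)c(CC=C(C)C)c3o2)cc1OCC=C(C)C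
F2 | step 10 | tert-butyl 2-methylbut-3-en-2-yl carbonate | CC(C)(C)OC(=O)OC(C)(C)C=C
F3 | step 10 | methyl 2-hydroxy-4-[6-(methoxymethoxy)-7-(3-methylbut-2-en-1-yl)-1-benzofuran-2-yl]-6-[(2-methylbut-3-en-2-yl)oxy]benzoate | COC(=O)c1c(O)cc(-c2cc3ccc(OCOC)c(CC=C(C)C)c3o2)cc1OC(C)(C)C=C
F4 | step 4 | 6-(methoxymethoxy)-1-benzofuran | COCOc1ccc2ccoc2c1
F5 | step 4 | [6-(methoxymethoxy)-1-benzofuran-2-yl]trimethylsilane | COCOc1ccc2cc([Si](C)(C)C)oc2c1
F6 | step 4 | [6-(methoxymethoxy)-7-(3-methylbut-2-en-1-yl)-1-benzofuran-2-yl]trimethylsilane | COCOc1ccc2cc([Si](C)(C)C)oc2c1CC=C(C)C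
F7 | step 7 | 2,4,6-trihydroxybenzoic acid | OC(=O)c1c(O)cc(O)cc1O
F8 | step 7 | 5,7-dihydroxy-2,2-dimethyl-4H-1,3-benzodioxin-4-one | CC1(C)OC(=O)c2c(O)cc(O)cc2O1
F9 | step 7 | 5-hydroxy-2,2-dimethyl-4-oxo-4H-1,3-benzodioxin-7-yl trifluoromethanesulfonate | CC1(C)OC(=O)c2c(O)cc(OS(=O)(=O)C(F)(F)F)cc2O1
F10 | step 7 | 5-hydroxy-7-[6-(methoxymethoxy)-7-(3-methylbut-2-en-1-yl)-1-benzofuran-2-yl]-2,2-dimethyl-4H-1,3-benzodioxin-4-one | CC1(C)OC(=O)c2c(O)cc(-c3cc4ccc(OCOC)c(CC=C(C)C)c4o3)cc2O1
F11 | step 13 | methyl 2,6-dihydroxy-3,5-bis(3-methylbut-2-en-1-yl)-4-[7-(3-methylbut-2-en-1-yl)-6-(trimethylsilyloxy)-1-benzofuran-2-yl]benzoate | COC(=O)c1c(O)c(CC=C(C)C)c(-c2cc3ccc(O[Si](C)(C)C)c(CC=C(C)C)c3o2)c(CC=C(C)C)c1O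
F0 | step 14 | none | none
A1 | alternative 1 | 2-[3,5-bis(tert-butyldimethylsilyloxy)-2,6-bis(3-methylbut-2-en-1-yl)phenyl]-7-(3-methylbut-2-en-1-yl)-1-benzofuran-6-ol | CC(C)=CCc1c(O)ccc2cc(-c3c(CC=C(C)C)c(O[Si](C)(C)C(C)(C)C)cc(O[Si](C)(C)C(C)(C)C)c3CC=C(C)C)oc12
A2 | alternative 1 | racemic 4-{5-[3,5-bis(tert-butyldimethylsilyloxy)-2,6-bis(3-methylbut-2-en-1-yl)phenyl]furan-2-yl}-1,1-diethoxy-7-methyloct-6-en-3-one | CCOC(OCC)CC(=O)C(CC=C(C)C)c1ccc(-c2c(CC=C(C)C)c(O[Si](C)(C)C(C)(C)C)cc(O[Si](C)(C)C(C)(C)C)c2CC=C(C)C)o1
A3 | alternative 2 | 2-[3,5-bis(methoxymethoxy)-2,6-bis(3-methylbut-2-en-1-yl)phenyl]-6-(methoxymethoxy)-7-(3-methylbut-2-en-1-yl)-1-benzofuran | COCOc1ccc2cc(-c3c(CC=C(C)C)c(OCOC)cc(OCOC)c3CC=C(C)C)oc2c1CC=C(C)C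
A4 | alternative 2 | {[2-({3,5-bis(methoxymethoxy)-2,6-bis(3-methylbut-2-en-1-yl)benzoyl}oxy)-4-(methoxymethoxy)-3-(3-methylbut-2-en-1-yl)phenyl]methyl}triphenylphosphonium bromide | COCOc1ccc(C[P+](c2ccccc2)(c2ccccc2)c2ccccc2)c(OC(=O)c2c(CC=C(C)C)c(OCOC)cc(OCOC)c2CC=C(C)C)c1CC=C(C)C.[Br-]
A5 | alternative 2 | 3,5-bis(methoxymethoxy)-2,6-bis(3-methylbut-2-en-1-yl)benzoic acid | OC(=O)c1c(CC=C(C)C)c(OCOC)cc(OCOC)c1CC=C(C)C
A6 | alternative 3 | 3-[6-(methoxymethoxy)-7-(3-methylbut-2-en-1-yl)-1-benzofuran-2-yl]-2,4-bis(3-methylbut-2-en-1-yl)-5-[(triisopropylsilyl)oxy]phenol | CC(C)=CCc1c(O)cc(O[Si](C(C)C)(C(C)C)C(C)C)c(CC=C(C)C)c1-c1cc2ccc(OCOC)c(CC=C(C)C)c2o1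
A7 | alternative 3 | racemic 3-[6-(methoxymethoxy)-7-(3-methylbut-2-en-1-yl)-1-benzofuran-2-yl]-2,4-bis(3-methylbut-2-en-1-yl)cyclobut-2-en-1-one | O=C1C(CC=C(C)C)=C(c2cc3ccc(OCOC)c(CC=C(C)C)c3o2)C1CC=C(C)C
A8 | alternative 3 | (ethynyloxy)tri(propan-2-yl)silane | C#CO[Si](C(C)C)(C(C)C)C(C)C
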